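**Retrosynthetic overview**
1. Target ⇐ C8 ketone (methylenation) ⇐ α-face cis-dihydroxylation of a C9=C10 enone ⇐ acylation of the 6-OH.
2. Seven-membered ring (formed last) ⇐ formal (4+3) annulation of a trans-1,4-dialdehyde with a β-ketophosphonate dianion: chelation-controlled aldol (C6–C7), then intramolecular HWE (C9=C10).
3. Dialdehyde ⇐ γ-lactone; the C1 quaternary centre (C1–C15 bond) comes from a light-driven, silicon-tethered radical conjugate methylation of a butenolide, delivered from the C4 hydroxyl.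
4. Butenolide (temporary ring) ⇐ dienol ether photooxygenation of a cyclopentenecarbaldehyde ⇐ ozonolysis/aldol ring contraction of (S)-terpinen-4-ol (five-membered ring first; only source of chirality).

Assumption: (S)-(+)-terpinen-4-ol is bought in ≥98% ee; atom labels C1–C15 in the text follow daucane numbering (C1 = C-methyl ring-fusion carbon, C4 = carbinol carbon bearing isopropyl, C5 = ring-fusion CH, C6–C10 = other seven-ring carbons, C14 = exocyclic CH2, C15 = angular methyl).

**Step 1**
Reactants: 1 (S)-(+)-terpinen-4-ol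
Product: 3 (5R)-5-hydroxy-2-methyl-5-(propan-2-yl)cyclopent-1-ene-1-carbaldehyde, via keto aldehyde 2 (not isolated)
Conditions: O3, CH2Cl2/MeOH, −78 °C; Me2S, −78 °C → rt; then piperidine, AcOH, PhMe, 50 °C
Reagents that add atoms: ozone, [O-][O+]=O
Why: Ozonolysis cleaves the only C=C and the amine/acid-mediated intramolecular aldol condensation (aldehyde enamine onto the methyl ketone) contracts the ring to the cyclopentenecarbaldehyde; the carbinol stereocentre (future C4) is carried over unchanged from 1.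

**Step 2**
Reactants: 3 (5R)-5-hydroxy-2-methyl-5-(propan-2-yl)cyclopent-1-ene-1-carbaldehyde
Product: 6 (6R)-6-hydroxy-6-(propan-2-yl)-3,4,5,6-tetrahydro-1H-cyclopenta[c]furan-1-one, via bis-silyl dienol ether 4 (not isolated), via silyloxy endoperoxide 5 (not isolated)
Conditions: KHMDS (2.2 equiv), TMSCl, THF, −78 °C; then O2, TPP (cat.), hν (white LEDs), CH2Cl2, −78 °C; then Et3N, 0 °C; 1 M HCl/THF work-up
Reagents that add atoms: oxygen, O=O; chlorotrimethylsilane, C[Si](C)(C)Cl (its silicon is present only in 4 and 5)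
Why: Kinetic deprotonation of the γ-methyl syn to the formyl group gives the s-cis 1-silyloxy diene, whose [4+2] photooxygenation with singlet oxygen and Kornblum–DeLaMare fragmentation of the peroxy-acetal C–H give the γ-hydroxy acid level that lactonises to the butenolide (C10 now oxygenated); no stereocentre is formed or touched.

**Step 3**
Reactants: 6 (6R)-6-hydroxy-6-(propan-2-yl)-3,4,5,6-tetrahydro-1H-cyclopenta[c]furan-1-one; 7 (bromomethyl)chlorodimethylsilane
Product: 10 (3aS,6R,6aS)-6-hydroxy-3a-methyl-6-(propan-2-yl)hexahydro-1H-cyclopenta[c]furan-1-one, via bromomethylsilyl ether 8 (not isolated), via bridged siloxane lactone 9 (not isolated)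
Conditions: 7, imidazole, CH2Cl2, 0 °C → rt; then (TMS)3SiH, 4CzIPN (2 mol %), MeCN, 450 nm LEDs, rt; then TBAF, DMF, 70 °C
Reagents that add atoms: (bromomethyl)chlorodimethylsilane 7, C[Si](C)(Cl)CBr
Why: Proposed new method: a visible-light, silyl-radical halogen-atom-transfer initiated 6-endo cyclisation of the O-tethered α-silylmethyl radical onto the electrophilic β-carbon (C1) of the tetrasubstituted butenolide, H-atom transfer from (TMS)3SiH to the resulting α-acyl radical and fluoride protodesilylation together amount to a hydroxyl-delivered conjugate methylation that forms the C1–C15 bond and the quaternary stereocentre; the nucleophilic radical prefers the enoate β-carbon over the 5-exo alternative (α-carbon), and the O–Si–C tether anchored on the C4 oxygen can reach C1 only on the hydroxyl face, so the methyl ends cis to OH (3aS), while the lactone α-centre settles as the cis-fused ring under the basic fluoride conditions; closest known reaction types are the tin-hydride radical cyclisation/protodesilylation of (bromomethyl)dimethylsilyl ethers (Stork reductive methylation) and photocatalytic silyl-radical XAT Giese additions, neither shown for a 6-endo closure onto a tetrasubstituted butenolide.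

**Step 4**
Reactants: 10 (3aS,6R,6aS)-6-hydroxy-3a-methyl-6-(propan-2-yl)hexahydro-1H-cyclopenta[c]furan-1-one
Product: 11 (1R,2R,3S)-2,3-bis(hydroxymethyl)-3-methyl-1-(propan-2-yl)cyclopentan-1-ol
Conditions: LiAlH4, THF, 0 °C → rt
Reagents that add atoms: none
Why: Hydride reduction of the γ-lactone to the 1,4-diol; no stereocentre changes.

**Step 5**
Reactants: 11 (1R,2R,3S)-2,3-bis(hydroxymethyl)-3-methyl-1-(propan-2-yl)cyclopentan-1-ol
Product: 13 (1S,2R,3R)-3-hydroxy-1-methyl-3-(propan-2-yl)cyclopentane-1,2-dicarbaldehyde, via cis-dialdehyde 12 (not isolated)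
Conditions: (COCl)2, DMSO, CH2Cl2, −78 °C; Et3N, −78 °C → rt, 12 h
Reagents that add atoms: none
Why: Swern oxidation of both primary alcohols, then amine-mediated epimerisation of the only enolisable centre (C5) to the thermodynamically preferred trans-dialdehyde (formyl trans to the neighbouring formyl and to the isopropyl group, cis to the small OH), which sets C5 with H on the α-face.

**Step 6**
Reactants: 13 (1S,2R,3R)-3-hydroxy-1-methyl-3-(propan-2-yl)cyclopentane-1,2-dicarbaldehyde; 14 dimethyl (2-oxopropyl)phosphonate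
Product: 16 (1S,2S,7R,10R)-2,10-dihydroxy-7-methyl-10-(propan-2-yl)bicyclo[5.3.0]dec-5-en-4-one, via aldol adduct 15 (not isolated)
Conditions: LiHMDS (1.0 equiv), MgBr2·OEt2, THF, −78 °C; then dianion of 14 (14 + LDA, 2 equiv; 1.1 equiv), −78 °C → rt
Reagents that add atoms: dimethyl (2-oxopropyl)phosphonate 14, COP(=O)(CC(C)=O)OC
Why: Formal (4+3) annulation: the γ-carbon of the β-ketophosphonate dianion adds to the aldehyde held in a six-membered Mg chelate with the cis C4 alkoxide, from the face anti to C1 (chelation-controlled aldol, sets C6 as 6α-OH), and the remaining phosphonate anion closes the seven-membered ring on the non-enolisable C10 aldehyde by intramolecular Horner–Wadsworth–Emmons olefination (ring-enforced Z enone).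

**Step 7**
Reactants: 16 (1S,2S,7R,10R)-2,10-dihydroxy-7-methyl-10-(propan-2-yl)bicyclo[5.3.0]dec-5-en-4-one; 17 3-methylbutanoyl chloride
Product: 18 (1S,2S,7R,10R)-10-hydroxy-7-methyl-4-oxo-10-(propan-2-yl)bicyclo[5.3.0]dec-5-en-2-yl 3-methylbutanoate
Conditions: 17, pyridine, DMAP (cat.), CH2Cl2, 0 °C
Reagents that add atoms: 3-methylbutanoyl chloride 17, CC(C)CC(=O)Cl
Why: DMAP-catalysed acylation is selective for the only secondary hydroxyl over the hindered tertiary one; C6 keeps its configuration.

**Step 8**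
Reactants: 18 (1S,2S,7R,10R)-10-hydroxy-7-methyl-4-oxo-10-(propan-2-yl)bicyclo[5.3.0]dec-5-en-2-yl 3-methylbutanoate
Product: 19 (1S,2S,5S,6S,7S,10R)-5,6,10-trihydroxy-7-methyl-4-oxo-10-(propan-2-yl)bicyclo[5.3.0]decan-2-yl 3-methylbutanoate
Conditions: OsO4 (5 mol %), NMO, citric acid, t-BuOH/H2O, rt
Reagents that add atoms: osmium tetroxide (catalytic oxygen carrier), O=[Os](=O)(=O)=O; 4-methylmorpholine N-oxide, C[N+]1([O-])CCOCC1; water, O
Why: Upjohn cis-dihydroxylation of the C9=C10 enone from the α-face, anti to the angular methyl on the adjacent quaternary C1, sets C9 and C10 (cis-diol, both α); the acidic buffer protects the β-acyloxy ketone from elimination.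

**Step 9**
Reactants: 19 (1S,2S,5S,6S,7S,10R)-5,6,10-trihydroxy-7-methyl-4-oxo-10-(propan-2-yl)bicyclo[5.3.0]decan-2-yl 3-methylbutanoate; 20 dibromomethane
Product: 21 (1S,2S,5R,6S,7S,10R)-5,6,10-trihydroxy-7-methyl-4-methylidene-10-(propan-2-yl)bicyclo[5.3.0]decan-2-yl 3-methylbutanoate (CNP0204264.1)
Conditions: 20, Zn, TiCl4, THF/CH2Cl2, 0 °C → rt
Reagents that add atoms: dibromomethane 20, BrCBr
Why: Takai–Lombardo methylenation converts the ketone into the exocyclic alkene under non-basic conditions that spare the ester, the free hydroxyls and the adjacent stereocentres.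

**Compound list**
1 | (S)-(+)-terpinen-4-ol [(1S)-4-methyl-1-(propan-2-yl)cyclohex-3-en-1-ol] | CC1=CC[C@](O)(C(C)C)CC1 | starting material
2 | (3S)-3-hydroxy-6-oxo-3-(propan-2-yl)heptanal | O=CC[C@](O)(C(C)C)CCC(C)=O | intermediate
3 | (5R)-5-hydroxy-2-methyl-5-(propan-2-yl)cyclopent-1-ene-1-carbaldehyde | O=CC1=C(C)CC[C@@]1(O)C(C)C | intermediate
4 | bis(trimethylsilyl) dienol ether of 3: {[(1E,2R)-5-methylidene-2-(propan-2-yl)-2-(trimethylsilyloxy)cyclopentylidene]methoxy}trimethylsilane | C[Si](C)(C)O/C=C1\C(=C)CC[C@@]1(O[Si](C)(C)C)C(C)C | intermediate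
5 | 1,4-endoperoxide of 4 (3-silyloxy-3,6-dihydro-1,2-dioxine fused to the cyclopentene; carbinol centre R; peroxy-acetal carbon an epimer mixture that is destroyed in the next event) | C[Si](C)(C)OC1OOCC2=C1[C@](O[Si](C)(C)C)(C(C)C)CC2 | intermediate
6 | (6R)-6-hydroxy-6-(propan-2-yl)-3,4,5,6-tetrahydro-1H-cyclopenta[c]furan-1-one | O=C1OCC2=C1[C@](O)(C(C)C)CC2 | intermediate
7 | (bromomethyl)chlorodimethylsilane | C[Si](C)(Cl)CBr | starting material
8 | (6R)-6-{[(bromomethyl)dimethylsilyl]oxy}-6-(propan-2-yl)-3,4,5,6-tetrahydro-1H-cyclopenta[c]furan-1-one | O=C1OCC2=C1[C@](O[Si](C)(C)CBr)(C(C)C)CC2 | intermediate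
9 | bridged siloxane lactone: cis-fused lactone 10 in which the 3a-CH2 and the C6 oxygen are joined through SiMe2 (O–SiMe2–CH2 bridge on the face of the former OH) | O=C1OC[C@@]23CC[C@@](O[Si](C)(C)C3)(C(C)C)[C@@H]12 | intermediate
10 | (3aS,6R,6aS)-6-hydroxy-3a-methyl-6-(propan-2-yl)hexahydro-1H-cyclopenta[c]furan-1-one (methyl cis to OH; cis-fused lactone) | O=C1OC[C@@]2(C)CC[C@@](O)(C(C)C)[C@@H]12 | intermediate
11 | (1R,2R,3S)-2,3-bis(hydroxymethyl)-3-methyl-1-(propan-2-yl)cyclopentan-1-ol | OC[C@@]1(C)CC[C@@](O)(C(C)C)[C@H]1CO | intermediate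
12 | (1S,2S,3R)-3-hydroxy-1-methyl-3-(propan-2-yl)cyclopentane-1,2-dicarbaldehyde (cis-dialdehyde) | O=C[C@@]1(C)CC[C@@](O)(C(C)C)[C@H]1C=O | intermediate
13 | (1S,2R,3R)-3-hydroxy-1-methyl-3-(propan-2-yl)cyclopentane-1,2-dicarbaldehyde (trans-dialdehyde) | O=C[C@@]1(C)CC[C@@](O)(C(C)C)[C@@H]1C=O | intermediate
14 | dimethyl (2-oxopropyl)phosphonate | COP(=O)(CC(C)=O)OC | starting material
15 | dimethyl {(4S)-4-[(1S,2S,5R)-2-formyl-5-hydroxy-2-methyl-5-(propan-2-yl)cyclopentyl]-4-hydroxy-2-oxobutyl}phosphonate | O=C[C@@]1(C)CC[C@@](O)(C(C)C)[C@@H]1[C@@H](O)CC(=O)CP(=O)(OC)OC | intermediate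
16 | (1S,2S,7R,10R)-2,10-dihydroxy-7-methyl-10-(propan-2-yl)bicyclo[5.3.0]dec-5-en-4-one (trans-fused) | O=C1C[C@H](O)[C@@H]2[C@](C)(CC[C@@]2(O)C(C)C)C=C1 | intermediate
17 | 3-methylbutanoyl chloride | CC(C)CC(=O)Cl | starting material
18 | (1S,2S,7R,10R)-10-hydroxy-7-methyl-4-oxo-10-(propan-2-yl)bicyclo[5.3.0]dec-5-en-2-yl 3-methylbutanoate | O=C1C[C@H](OC(=O)CC(C)C)[C@@H]2[C@](C)(CC[C@@]2(O)C(C)C)C=C1 | intermediate
19 | (1S,2S,5S,6S,7S,10R)-5,6,10-trihydroxy-7-methyl-4-oxo-10-(propan-2-yl)bicyclo[5.3.0]decan-2-yl 3-methylbutanoate | O=C1C[C@H](OC(=O)CC(C)C)[C@@H]2[C@](C)(CC[C@@]2(O)C(C)C)[C@H](O)[C@@H]1O | intermediate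
20 | dibromomethane | BrCBr | starting material
21 | (1S,2S,5R,6S,7S,10R)-5,6,10-trihydroxy-7-methyl-4-methylidene-10-(propan-2-yl)bicyclo[5.3.0]decan-2-yl 3-methylbutanoate (6α-isovaleroyloxy-dauc-8(14)-ene-4β,9α,10α-triol) | C=C1C[C@H](OC(=O)CC(C)C)[C@@H]2[C@](C)(CC[C@@]2(O)C(C)C)[C@H](O)[C@@H]1O | target

**Totals**
Total step count: 9 (one linear sequence; intermediates 2, 4, 5, 8, 9, 12 and 15 are carried on without isolation).
Longest linear sequence: 9 steps from 1.

**Three steps most likely to fail**

Step 2 (γ-oxygenation of the enal). The risks are γ-deprotonation at the ring CH2 instead of the methyl, and Kornblum–DeLaMare cleavage at the wrong C–H. Fallback, setting out from 3: Pinnick oxidation (NaClO2, NaH2PO4, 2-methyl-2-butene) gives (5R)-5-hydroxy-2-methyl-5-(propan-2-yl)cyclopent-1-ene-1-carboxylic acid F1. Esterification with TMSCHN2 gives the methyl ester F2. Wohl–Ziegler bromination (NBS, AIBN, PhCF3, reflux) gives the γ-bromomethyl ester F3, which lactonises on heating with loss of bromomethane and comes back to the route at 6.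

Step 3 (the proposed new photochemical radical methylation). The risks are 5-exo attack at the enoate α-carbon, strain in the bridged transition state, and sluggish protodesilylation at the neopentyl C–Si bond. Fallback with known chemistry, setting out from 6: Corey–Chaykovsky cyclopropanation with dimethylsulfoxonium methylide (Me3S(O)I, NaH, DMSO) adds CH2 across the butenolide C=C on the face anti to the isopropyl group (the hydroxyl face) to give the cyclopropane-fused lactone F4. Reductive cleavage of the exocyclic cyclopropane bond α to the lactone carbonyl (Li/NH3, t-BuOH, or SmI2/HMPA) turns that CH2 into the angular methyl and comes back to the route at 10.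

Step 6 (one-flask aldol/HWE annulation). The risks are attack of the dianion at the C10 aldehyde, enolisation or retro-aldol opening of the β-hydroxy aldehyde under strongly basic conditions, and dehydration of the β-hydroxy enone. Fallback, setting out from 13: a MgBr2·OEt2-mediated Mukaiyama aldol with 2-(trimethylsilyloxy)buta-1,3-diene (non-basic; only the chelated C6 aldehyde is activated) gives the β-hydroxy vinyl ketone F5. Aldehyde-selective Takai methylenation (CH2I2, Zn, Ti(OiPr)4) of the remaining C10 aldehyde gives the vinyl compound F6. Ring-closing metathesis (Grubbs II, CH2Cl2, 40 °C) forms C9=C10 with loss of ethene and comes back to the route at 16.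

**Further compounds**
F1 | step 2 | (5R)-5-hydroxy-2-methyl-5-(propan-2-yl)cyclopent-1-ene-1-carboxylic acid | OC(=O)C1=C(C)CC[C@@]1(O)C(C)C
F2 | step 2 | methyl (5R)-5-hydroxy-2-methyl-5-(propan-2-yl)cyclopent-1-ene-1-carboxylate | COC(=O)C1=C(C)CC[C@@]1(O)C(C)C
F3 | step 2 | methyl (5R)-2-(bromomethyl)-5-hydroxy-5-(propan-2-yl)cyclopent-1-ene-1-carboxylate | COC(=O)C1=C(CBr)CC[C@@]1(O)C(C)C
F4 | step 3 | cyclopropane-fused lactone (CH2 bridging the two ring-fusion carbons of 6 on the hydroxyl face; carbinol centre as in 6) | O=C1OC[C@]23C[C@]12[C@](O)(C(C)C)CC3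
F5 | step 6 | (1S,2S,3R)-3-hydroxy-2-[(1S)-1-hydroxy-3-oxopent-4-en-1-yl]-1-methyl-3-(propan-2-yl)cyclopentane-1-carbaldehyde | O=C[C@@]1(C)CC[C@@](O)(C(C)C)[C@@H]1[C@@H](O)CC(=O)C=C
F6 | step 6 | (5S)-5-[(1S,2R,5R)-2-ethenyl-5-hydroxy-2-methyl-5-(propan-2-yl)cyclopentyl]-5-hydroxypent-1-en-3-one | C=C[C@@]1(C)CC[C@@](O)(C(C)C)[C@@H]1[C@@H](O)CC(=O)C=C
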